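The disconnection cuts the 5,7-dihydroxychromone of unit 2 (benzo ring D, pyranone ring F, atoms O1 to C8a) at C4a-C5 and O1-C2. The feature exploited is its polyketide oxygen pattern: C2, C4, C8a, C7 and C5 each bear oxygen. C5 to C8a are stored as a 4-hydroxy-2-pyranone and C2/C3 as an alkyne, linked by the C4a methylene and the C4 ketone. One treatment with Mg(OMe)2 should open the lactone, close ring D by Claisen condensation and close ring F by oxa-Michael addition. The precursor is a 4-hydroxy-6-(2-oxo-4-arylbut-3-ynyl)-2-pyranone whose aryl ring E already carries the tribenzylated 7-methoxyflavone (rings A, B, C).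

Key step: step 10

**Labels.** Unit 1 consists of benzo ring A, pyranone ring C and the 4-oxygenated phenyl ring B. Ring E is the central phenol ring. Unit 2 consists of rings D and F. Locants C2 to C8a in steps 9 and 10 are those of the unit 2 chromone. Ar = 4-(benzyloxy)-3-{5-(benzyloxy)-2-[4-(benzyloxy)phenyl]-7-methoxy-4-oxo-4H-chromen-3-yl}phenyl.

**Assumption.** The target SMILES has no stereodescriptor, so the hindered ring C-ring E axis is treated as configurationally unassigned and no stereocontrol is planned.

**Design points.**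
- (a) The ring C-ring E bond is made by cross-coupling. No ortho-oxygenated deoxybenzoin has to be made under Lewis acid, where benzofuran formation or benzyl loss threatens. The methoxy group is bought in place, so no polyphenol needs selective methylation.
- (b) The three spectator phenols are benzyl ethers, which are released together in one step. The ether on O5 of unit 1 is needed during the key step.
- (c) The pyranone 4-OH stays free, because its anion is the form for which magnesium-mediated folding is known. The ynone is liberated only at an acidic quench.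

Step 1
Reactants: 1 1-(2,6-dihydroxy-4-methoxyphenyl)ethan-1-one
Product: 2 1-[2-(benzyloxy)-6-hydroxy-4-methoxyphenyl]ethan-1-one
Conditions: BnBr (1.05 equiv), K2CO3, acetone, reflux
Reagents that add atoms: benzyl bromide, BrCc1ccccc1
Why: Williamson ether synthesis in which the first alkylation leaves the remaining phenol locked in a strong hydrogen bond to the ketone, so one equivalent of benzyl bromide should stop at the monoether of the symmetric diol.

Step 2
Reactants: 2 1-[2-(benzyloxy)-6-hydroxy-4-methoxyphenyl]ethan-1-one; 3 4-(benzyloxy)benzoyl chloride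
Product: 6 5-(benzyloxy)-2-[4-(benzyloxy)phenyl]-7-methoxy-4H-chromen-4-one, via dilithio enolate 4 (not isolated), via diketone 5 (not isolated)
Conditions: LiN(SiMe3)2 (3.2 equiv), THF, -78 to -10 °C; 3, -78 °C to rt; AcOH quench, THF distilled off; AcOH, 110 °C
Reagents that add atoms: none
Why: Baker-Venkataraman-type C-aroylation of the preformed enolate (any O-aroyl ester rearranges under the excess base to the same diketone) followed by cyclodehydration of the 2-hydroxyaryl 1,3-diketone in acetic acid buffered by the lithium acetate formed at the quench, a medium mild enough for the acid-labile peri benzyl ether.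

Step 3
Reactants: 6 5-(benzyloxy)-2-[4-(benzyloxy)phenyl]-7-methoxy-4H-chromen-4-one
Product: 8 5-(benzyloxy)-2-[4-(benzyloxy)phenyl]-3-iodo-7-methoxy-4H-chromen-4-one, via 3-lithioflavone 7 (not isolated)
Conditions: LiN(iPr)2 (1.3 equiv), THF, -78 °C; I2, THF, -78 °C
Reagents that add atoms: iodine, II
Why: Directed deprotonation-iodination, in which C3-H is the most acidic C-H of a flavone and its lithio species is held by the C4 carbonyl oxygen at -78 °C, so iodine is placed at C3 and not at the electron-rich C6 or C8 that an electrophilic iodination would attack.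

Step 4
Reactants: 9 4-bromo-2-iodophenol
Product: 10 1-(benzyloxy)-4-bromo-2-iodobenzene
Conditions: BnBr, K2CO3, DMF, rt
Reagents that add atoms: benzyl bromide, BrCc1ccccc1
Why: Williamson ether synthesis on an acidic halophenol, under which neither aryl halide reacts.

Step 5
Reactants: 10 1-(benzyloxy)-4-bromo-2-iodobenzene
Product: 12 2-[2-(benzyloxy)-5-bromophenyl]-4,4,5,5-tetramethyl-1,3,2-dioxaborolane, via aryl Grignard reagent 11 (not isolated)
Conditions: iPrMgCl·LiCl, THF, -20 °C; iPrOBpin, -20 °C to rt; cold 1 M HCl work-up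
Reagents that add atoms: 2-isopropoxy-4,4,5,5-tetramethyl-1,3,2-dioxaborolane, CC(C)OB1OC(C)(C)C(C)(C)O1
Why: Halogen-magnesium exchange is much faster at C-I than at C-Br and is assisted by the ortho oxygen, and the aryl Grignard reagent is then trapped by the alkoxyboronate (electrophilic borylation).

Step 6
Reactants: 8 5-(benzyloxy)-2-[4-(benzyloxy)phenyl]-3-iodo-7-methoxy-4H-chromen-4-one; 12 2-[2-(benzyloxy)-5-bromophenyl]-4,4,5,5-tetramethyl-1,3,2-dioxaborolane
Product: 13 5-(benzyloxy)-3-[2-(benzyloxy)-5-bromophenyl]-2-[4-(benzyloxy)phenyl]-7-methoxy-4H-chromen-4-one (Ar-Br)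
Conditions: Pd(PPh3)4 (5 mol%), K2CO3, 1,4-dioxane/H2O, 80 °C
Reagents that add atoms: none
Why: Suzuki-Miyaura coupling in which triphenylphosphine-ligated zerovalent palladium inserts into the electron-poor C3-I bond of the iodoenone far faster than into the electron-rich aryl C-Br bond, so the bromide is kept for step 8.

Step 7
Reactants: 14 propiolic acid
Product: 15 N-methoxy-N-methylprop-2-ynamide
Conditions: MeNHOMe·HCl, DCC, N-methylmorpholine (slow addition), CH2Cl2, -10 to 0 °C
Reagents that add atoms: N,O-dimethylhydroxylamine hydrochloride, CNOC.Cl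
Why: Carbodiimide amide coupling run cold with the amine liberated slowly from its salt, so that N-acylation outruns aza-Michael addition to the triple bond.

Step 8
Reactants: 13 Ar-Br; 15 N-methoxy-N-methylprop-2-ynamide
Product: 16 3-Ar-N-methoxy-N-methylprop-2-ynamide
Conditions: Pd(PhCN)2Cl2 (3 mol%), [HP(t-Bu)3]BF4 (6 mol%), CuI (2 mol%), i-Pr2NH, 1,4-dioxane, rt to 45 °C, degassed
Reagents that add atoms: none
Why: Sonogashira coupling in which the bulky electron-rich phosphine allows oxidative addition of the para-alkoxy aryl bromide near room temperature, where the electron-poor alkyne should not oligomerise and the hindered amine should not add to it.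

Step 9
Reactants: 16 3-Ar-N-methoxy-N-methylprop-2-ynamide; 17 triacetic acid lactone (4-hydroxy-6-methyl-2H-pyran-2-one)
Product: 20 4-hydroxy-6-(2-oxo-4-Ar-but-3-yn-1-yl)-2H-pyran-2-one, via dilithio lactone 18 (not isolated), via tetrahedral adduct 19 (not isolated)
Conditions: 17 (2 equiv), LiN(iPr)2 (4.2 equiv), THF, -78 to 0 °C; 16, THF, -78 °C; inverse quench into cold 1 M HCl
Reagents that add atoms: none
Why: Claisen-type acylation of the triacetic acid lactone dianion, which reacts at its more basic C6 methylene carbon, by a Weinreb amide whose chelated adduct 19 withholds the ynone until the acidic inverse quench, so that over-addition, conjugate addition and attack of the released amine on the ynone are avoided.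

Step 10
Reactants: 20 4-hydroxy-6-(2-oxo-4-Ar-but-3-yn-1-yl)-2H-pyran-2-one
Product: 24 2-Ar-5,7-dihydroxy-4H-chromen-4-one (tribenzyl ether of the target), via triketo ester 21 (not isolated), via acylphloroglucinol ynone 22 (not isolated), via methanol adduct 23 (not isolated)
Conditions: Mg(OMe)2 (10 equiv), dry MeOH/THF, 65 °C, argon; then 1 M HCl, 40 °C
Reagents that add atoms: none
Why: Proposed new method: Mg(OMe)2 deprotonates 20, methoxide then opens the lactone at the pyranone carbonyl (future C5), and the chain is held as the magnesium chelate of triketo ester 21, in which C2 is still latent in the triple bond. The C4a methylene, acidified by the C4 and C8a carbonyls, attacks the ester carbon (6-exo-trig Claisen/Dieckmann closure, C4a-C5), methanol is expelled and enolisation gives aromatic ring D in 22. Ring F closes when the oxygen on C8a attacks C2, directly (6-endo-dig oxa-Michael) or by addition-elimination on the methanol adduct 23 (6-endo-trig); such O-C2 closures are reversible in methoxide whereas aromatisation of ring D is not, so the order of the two bond formations should not matter, and the warm acid finish converts any remaining 23. The closest known reaction types are the magnesium methoxide Claisen folding of 6-(2-oxoalkyl)-4-hydroxy-2-pyranones to acylphloroglucinols and the base-induced 6-endo cyclisation of 2-hydroxyaryl ynones to flavones, which have not been run as one cascade or with an alkynyl ketone in the chain. The selectivity needed is Claisen over aldol folding (C6 onto C4, leading to a resorcylate), and it rests on the substrate: C4 sits in an enolised magnesium 1,3-diketonate and becomes a vinylogous ester once methanol has added, so the methyl ester is the only good acceptor left, and a strictly dry medium keeps C2 from turning into a further ketone with extra folding modes. No stereocentre is created, closure through either hydroxyl next to the acyl group of the symmetric ring D gives the same chromone, conjugate attack at C2 rather than C3 rules out the aurone, and the benzyl group on O5 of unit 1 stops that chromone from binding magnesium or isomerising after reversible methoxide opening.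

Step 11
Reactants: 24 2-Ar-5,7-dihydroxy-4H-chromen-4-one
Product: 25 target CNP0284832.0, 2-{4-hydroxy-3-[5-hydroxy-2-(4-hydroxyphenyl)-7-methoxy-4-oxo-4H-chromen-3-yl]phenyl}-5,7-dihydroxy-4H-chromen-4-one
Conditions: H2 (1 atm), Pd/C (10 wt% palladium on carbon), THF/MeOH, rt
Reagents that add atoms: none
Why: Catalytic hydrogenolysis of aryl benzyl ethers, under which the aryl methyl ether and the two vinylogous-ester C2=C3 bonds of the chromones are inert at one atmosphere.

**Compound list**

1 | 1-(2,6-dihydroxy-4-methoxyphenyl)ethan-1-one | CC(=O)c1c(O)cc(OC)cc1O | starting material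
2 | 1-[2-(benzyloxy)-6-hydroxy-4-methoxyphenyl]ethan-1-one | CC(=O)c1c(O)cc(OC)cc1OCc1ccccc1 | intermediate
3 | 4-(benzyloxy)benzoyl chloride | O=C(Cl)c1ccc(OCc2ccccc2)cc1 | starting material
4 | dilithio enolate-phenoxide of 2 (not isolated) | [Li]OC(=C)c1c(O[Li])cc(OC)cc1OCc1ccccc1 | intermediate
5 | 1-[2-(benzyloxy)-6-hydroxy-4-methoxyphenyl]-3-[4-(benzyloxy)phenyl]propane-1,3-dione (not isolated) | O=C(CC(=O)c1ccc(OCc2ccccc2)cc1)c1c(O)cc(OC)cc1OCc1ccccc1 | intermediate
6 | 5-(benzyloxy)-2-[4-(benzyloxy)phenyl]-7-methoxy-4H-chromen-4-one | COc1cc(OCc2ccccc2)c2c(=O)cc(-c3ccc(OCc4ccccc4)cc3)oc2c1 | intermediate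
7 | 3-lithio derivative of 6 (not isolated) | [Li]c1c(-c2ccc(OCc3ccccc3)cc2)oc2cc(OC)cc(OCc3ccccc3)c2c1=O | intermediate
8 | 5-(benzyloxy)-2-[4-(benzyloxy)phenyl]-3-iodo-7-methoxy-4H-chromen-4-one | COc1cc(OCc2ccccc2)c2c(=O)c(I)c(-c3ccc(OCc4ccccc4)cc3)oc2c1 | intermediate
9 | 4-bromo-2-iodophenol | Oc1ccc(Br)cc1I | starting material
10 | 1-(benzyloxy)-4-bromo-2-iodobenzene | Brc1ccc(OCc2ccccc2)c(I)c1 | intermediate
11 | [2-(benzyloxy)-5-bromophenyl]magnesium chloride (not isolated) | Cl[Mg]c1cc(Br)ccc1OCc1ccccc1 | intermediate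
12 | 2-[2-(benzyloxy)-5-bromophenyl]-4,4,5,5-tetramethyl-1,3,2-dioxaborolane | CC1(C)OB(c2cc(Br)ccc2OCc2ccccc2)OC1(C)C | intermediate
13 | 5-(benzyloxy)-3-[2-(benzyloxy)-5-bromophenyl]-2-[4-(benzyloxy)phenyl]-7-methoxy-4H-chromen-4-one (Ar-Br) | COc1cc(OCc2ccccc2)c2c(=O)c(-c3cc(Br)ccc3OCc3ccccc3)c(-c3ccc(OCc4ccccc4)cc3)oc2c1 | intermediate
14 | propiolic acid | C#CC(=O)O | starting material
15 | N-methoxy-N-methylprop-2-ynamide | C#CC(=O)N(C)OC | intermediate
16 | 3-Ar-N-methoxy-N-methylprop-2-ynamide | CON(C)C(=O)C#Cc1ccc(OCc2ccccc2)c(-c2c(-c3ccc(OCc4ccccc4)cc3)oc3cc(OC)cc(OCc4ccccc4)c3c2=O)c1 | intermediate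
17 | triacetic acid lactone, 4-hydroxy-6-methyl-2H-pyran-2-one | Cc1cc(O)cc(=O)o1 | starting material
18 | dilithio derivative of 17, lithiated at O4 and at the C6 methyl carbon (not isolated) | [Li]Cc1cc(O[Li])cc(=O)o1 | intermediate
19 | tetrahedral lithium adduct of 18 and 16, racemic, centre lost at the quench (not isolated) | CON(C)C(O[Li])(Cc1cc(O[Li])cc(=O)o1)C#Cc1ccc(OCc2ccccc2)c(-c2c(-c3ccc(OCc4ccccc4)cc3)oc3cc(OC)cc(OCc4ccccc4)c3c2=O)c1 | intermediate
20 | 4-hydroxy-6-(2-oxo-4-Ar-but-3-yn-1-yl)-2H-pyran-2-one (key-step precursor) | O=c1cc(O)cc(CC(=O)C#Cc2ccc(OCc3ccccc3)c(-c3c(-c4ccc(OCc5ccccc5)cc4)oc4cc(OC)cc(OCc5ccccc5)c4c3=O)c2)o1 | intermediate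
21 | methyl 9-Ar-3,5,7-trioxonon-8-ynoate, drawn in the keto form, present as magnesium chelate (not isolated) | COC(=O)CC(=O)CC(=O)CC(=O)C#Cc1ccc(OCc2ccccc2)c(-c2c(-c3ccc(OCc4ccccc4)cc3)oc3cc(OC)cc(OCc4ccccc4)c3c2=O)c1 | intermediate
22 | 3-Ar-1-(2,4,6-trihydroxyphenyl)prop-2-yn-1-one (not isolated) | O=C(C#Cc1ccc(OCc2ccccc2)c(-c2c(-c3ccc(OCc4ccccc4)cc3)oc3cc(OC)cc(OCc4ccccc4)c3c2=O)c1)c1c(O)cc(O)cc1O | intermediate
23 | 3-Ar-3-methoxy-1-(2,4,6-trihydroxyphenyl)prop-2-en-1-one, mixture of double-bond isomers that converge (not isolated) | COC(=CC(=O)c1c(O)cc(O)cc1O)c1ccc(OCc2ccccc2)c(-c2c(-c3ccc(OCc4ccccc4)cc3)oc3cc(OC)cc(OCc4ccccc4)c3c2=O)c1 | intermediate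
24 | 2-Ar-5,7-dihydroxy-4H-chromen-4-one (tribenzyl ether of the target, key-step product) | COc1cc(OCc2ccccc2)c2c(=O)c(-c3cc(-c4cc(=O)c5c(O)cc(O)cc5o4)ccc3OCc3ccccc3)c(-c3ccc(OCc4ccccc4)cc3)oc2c1 | intermediate
25 | CNP0284832.0, 2-{4-hydroxy-3-[5-hydroxy-2-(4-hydroxyphenyl)-7-methoxy-4-oxo-4H-chromen-3-yl]phenyl}-5,7-dihydroxy-4H-chromen-4-one | COc1cc(O)c2c(=O)c(-c3cc(-c4cc(=O)c5c(O)cc(O)cc5o4)ccc3O)c(-c3ccc(O)cc3)oc2c1 | target

Total step count: 11. Longest linear sequence: 8 steps (1, 2, 3, 6, 8, 9, 10, 11).

**Steps most likely to fail**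

Step 10. Several processes may outrun the Claisen closure: aldol-type folding of C6 onto C4, carbon Michael closure of the C8 methylene onto the alkyne, or methanolytic fragmentation of the chain. Poorly soluble magnesium salts may also stall the lactone opening. The fallback uses only known reactions, sets out from 16 and comes back at 24. Phloroglucinol is treated with MOMCl and i-Pr2NEt to give 1,3,5-tris(methoxymethoxy)benzene F1. n-BuLi in THF at 0 °C lithiates it between two acetal oxygens to give 2,4,6-tris(methoxymethoxy)phenyllithium F2. This adds to the Weinreb amide 16 at -78 °C to give the tris(methoxymethyl)-protected aryl ynone F3. HCl in MeOH removes the three acetals to give 22, and catalytic DMAP in DMF closes 22 in the 6-endo mode to 24. Ring D is then brought in ready-made, and steps 9 and 10 are bypassed.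

Step 9. The delocalised dianion may add in conjugate fashion to the alkynyl amide. Low solubility of the dianion or proton transfer may also leave the acylation incomplete. The fallback sets out from 16 and comes back at 20. i-Bu2AlH in THF at -78 °C reduces the Weinreb amide to the 3-Ar-propynal F4. The dianion 18 adds to the aldehyde carbonyl, an aldol-type 1,2-addition that is a standard reaction of this dianion, to give the racemic propargylic alcohol F5. MnO2 in CH2Cl2/THF oxidises this activated alcohol to the ynone 20.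

Step 8. Oxidative addition of the electron-rich bromide may be slow enough for base-induced oligomerisation or oxidative dimerisation of the electron-poor alkyne to take over. The fallback sets out from 13 and comes back at 16. Sonogashira coupling with trimethylsilylacetylene, an alkyne that tolerates heat (PdCl2(PPh3)2, CuI, Et3N, DMF, 80 °C), gives the silyl alkyne F6. K2CO3 in MeOH/THF gives the terminal alkyne F7. Coupling of F7 with N-methoxy-N-methylcarbamoyl chloride under PdCl2(PPh3)2/CuI/Et3N (acyl Sonogashira type) gives 16.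

**Further compounds**

F1 | step 10 | 1,3,5-tris(methoxymethoxy)benzene | COCOc1cc(OCOC)cc(OCOC)c1
F2 | step 10 | 2,4,6-tris(methoxymethoxy)phenyllithium | [Li]c1c(OCOC)cc(OCOC)cc1OCOC
F3 | step 10 | 3-Ar-1-[2,4,6-tris(methoxymethoxy)phenyl]prop-2-yn-1-one | COCOc1cc(OCOC)c(C(=O)C#Cc2ccc(OCc3ccccc3)c(-c3c(-c4ccc(OCc5ccccc5)cc4)oc4cc(OC)cc(OCc5ccccc5)c4c3=O)c2)c(OCOC)c1
F4 | step 9 | 3-Ar-prop-2-ynal | O=CC#Cc1ccc(OCc2ccccc2)c(-c2c(-c3ccc(OCc4ccccc4)cc3)oc3cc(OC)cc(OCc4ccccc4)c3c2=O)c1
F5 | step 9 | 4-hydroxy-6-(2-hydroxy-4-Ar-but-3-yn-1-yl)-2H-pyran-2-one, racemic | OC(Cc1cc(O)cc(=O)o1)C#Cc1ccc(OCc2ccccc2)c(-c2c(-c3ccc(OCc4ccccc4)cc3)oc3cc(OC)cc(OCc4ccccc4)c3c2=O)c1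
F6 | step 8 | Ar-ethynyl(trimethyl)silane | C[Si](C)(C)C#Cc1ccc(OCc2ccccc2)c(-c2c(-c3ccc(OCc4ccccc4)cc3)oc3cc(OC)cc(OCc4ccccc4)c3c2=O)c1
F7 | step 8 | Ar-acetylene (terminal alkyne) | C#Cc1ccc(OCc2ccccc2)c(-c2c(-c3ccc(OCc4ccccc4)cc3)oc3cc(OC)cc(OCc4ccccc4)c3c2=O)c1
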